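The route rests on cutting the C3a–C7a bond, which is shared by the cyclohexane (ring A) and the butenolide (ring B). C7a carries O1, and C3a is the β-carbon of the O1–C2(=O)–C3H=C3a enoate. Both rings therefore unravel to a methyl ketone, a terminal alkyne and CO. A molybdenum-mediated hetero-Pauson–Khand reaction of an acyclic (R)-β-silyloxy alkynyl ketone should form C3a–C7a, C3–C2 and C2–O1 in one operation and set C7a from C6. The chair-like closure leads to the 6-epi series. The closing Mitsunobu esterification with palmitic acid therefore inverts C6 and installs the ester in the same step.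

Key step: step 6

Remark: the loliolide numbering (O1, C2, C3, C3a, C4, C5, C6, C7, C7a) is used for the corresponding atoms of every intermediate. Compounds 1, 5 and 14 are taken to be commercially available.

Step 1
Reactants: 1 2,2-dimethylpent-4-enal
Product: 2 3,3-dimethylhex-5-en-1-yne
Conditions: dimethyl (1-diazo-2-oxopropyl)phosphonate, K2CO3, MeOH, 0 °C to rt; volatile product kept as a dried CH2Cl2 solution
Reagents that add atoms: dimethyl (1-diazo-2-oxopropyl)phosphonate, CC(=O)C(=[N+]=[N-])P(=O)(OC)OC
Why: Seyferth–Gilbert homologation in the Ohira–Bestmann variant turns the aldehyde into the terminal alkyne (C3a≡C3) under mild base, and the aldehyde has no α-hydrogen, so enolisation cannot compete and the alkene is untouched.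

Step 2
Reactants: 2 3,3-dimethylhex-5-en-1-yne
Product: 4 3,3-dimethylpent-4-ynal, via ozonide 3 (not isolated)
Conditions: O3 (about 1 equiv), CH2Cl2, −78 °C; then Me2S, −78 °C to rt
Reagents that add atoms: ozone, [O-][O+]=O
Why: Ozonolysis (Criegee mechanism) should be chemoselective because ozone adds to the monosubstituted alkene far faster than to the hindered terminal alkyne, and Me2S reduces ozonide 3 to the aldehyde without over-oxidation.

Step 3
Reactants: 4 3,3-dimethylpent-4-ynal; 5 tributyl(2-methylallyl)stannane
Product: 7 (S)-2,6,6-trimethyloct-1-en-7-yn-4-ol, via stannyl ether 6 (not isolated)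
Conditions: (S)-BINOL (20 mol %), Ti(OiPr)4 (10 mol %), 4 Å MS, CH2Cl2, −20 °C; aq. NaHCO3 work-up
Reagents that add atoms: none
Why: Keck asymmetric allylation in its methallylstannane variant, in which the (S)-BINOL–titanium Lewis acid shields one face of the unbranched aldehyde and so sets C6 in the sense established for such aldehydes (descriptor S here), while the terminal alkyne is inert.

Step 4
Reactants: 7 (S)-2,6,6-trimethyloct-1-en-7-yn-4-ol
Product: 8 (S)-tert-butyldimethyl[(2,6,6-trimethyloct-1-en-7-yn-4-yl)oxy]silane
Conditions: TBSCl, imidazole, DMF, rt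
Reagents that add atoms: tert-butyldimethylsilyl chloride (TBSCl), CC(C)(C)[Si](C)(C)Cl
Why: Imidazole-promoted silylation of a secondary alcohol leaves C6 untouched, removes the O–H group that could interfere at molybdenum or open a retro-aldol path later, and supplies a bulky group that will insist on an equatorial position in step 6.

Step 5
Reactants: 8 (S)-tert-butyldimethyl[(2,6,6-trimethyloct-1-en-7-yn-4-yl)oxy]silane
Product: 10 (R)-4-(tert-butyldimethylsilyloxy)-6,6-dimethyloct-7-yn-2-one, via ozonide 9 (not isolated)
Conditions: O3 (about 1 equiv), CH2Cl2, −78 °C; then Me2S, −78 °C to rt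
Reagents that add atoms: ozone, [O-][O+]=O
Why: Ozonolysis (Criegee mechanism) of the electron-rich 1,1-disubstituted alkene outruns attack on the alkyne and unveils the C7a methyl ketone under neutral conditions, with C6 spatially unchanged (S becomes R only through the change of priorities).

Step 6
Reactants: 10 (R)-4-(tert-butyldimethylsilyloxy)-6,6-dimethyloct-7-yn-2-one
Product: 12 (6R,7aR)-6-(tert-butyldimethylsilyloxy)-4,4,7a-trimethyl-5,6,7,7a-tetrahydro-1-benzofuran-2(4H)-one, via oxamolybdacyclopentene 11 (not isolated)
Conditions: Mo(CO)3(DMF)3 (2 equiv, prepared beforehand from Mo(CO)6 in DMF), THF (0.02 M), Ar, rt to 60 °C; then air, filtration through SiO2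
Reagents that add atoms: tricarbonyltris(N,N-dimethylformamide)molybdenum, Mo(CO)3(DMF)3 (delivers one CO), [Mo].[C-]#[O+].[C-]#[O+].[C-]#[O+].CN(C)C=O.CN(C)C=O.CN(C)C=O
Why: Proposed new method: loss of DMF lets zerovalent molybdenum bind the terminal alkyne and the ketone C=O side by side, oxidative cyclisation joins the inner alkyne carbon C3a to the carbonyl carbon C7a to give oxamolybdacyclopentene 11 (divalent molybdenum), CO migrates into the Mo–C3 bond, and C–O reductive elimination releases the butenolide. The closest known reaction type is the molybdenum-mediated hetero-Pauson–Khand reaction of 1,7-alkynyl aldehydes, which builds the same tetrahydrobenzofuranone core, supported by the cyclocarbonylation of alkenyl and allenyl ketones with titanium, molybdenum and ruthenium carbonyl reagents; the new element is an unactivated alkynyl methyl ketone as substrate. Ring A closes 6-exo-dig at the alkyne and 6-exo-trig at the carbonyl group, helped by the Thorpe–Ingold effect of the C4 gem-dimethyl group, and ring B closes by reductive elimination from the six-membered acyl-oxa-molybdacycle, so that overall a [2+2+1] cycloaddition takes place. The one new stereocentre, C7a, is controlled by C6: in the chair-like transition state the carbonyl oxygen must lie in the plane of the metallacycle (pseudo-equatorial), the C7a methyl group is therefore axial, and the OTBS group stays equatorial to avoid the syn-axial methyl groups on C4 and C7a, which places O1 and the C6 oxygen cis, that is (6R,7aR). The step needs regioselectivity, which the tether fixes because only C3a can reach the ketone; it needs the intramolecular pair to win over alkyne oligomerisation, which dilution and the gem-dimethyl group favour; and it needs the β-silyloxy ketone to survive, which the neutral medium secures.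

Step 7
Reactants: 12 (6R,7aR)-6-(tert-butyldimethylsilyloxy)-4,4,7a-trimethyl-5,6,7,7a-tetrahydro-1-benzofuran-2(4H)-one
Product: 13 (6R,7aR)-6-hydroxy-4,4,7a-trimethyl-5,6,7,7a-tetrahydro-1-benzofuran-2(4H)-one (6-epi-loliolide)
Conditions: HF·pyridine, THF, 0 °C to rt
Reagents that add atoms: none
Why: Fluoride-induced Si–O cleavage is driven by the strong Si–F bond, and the non-basic HF·pyridine leaves the butenolide, the tertiary C7a–O1 bond and both stereocentres untouched.

Step 8
Reactants: 13 6-epi-loliolide; 14 palmitic acid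
Product: 16 (-)-3-O-palmitoylloliolide, via alkoxyphosphonium palmitate 15 (not isolated)
Conditions: PPh3, DIAD, toluene, 0 °C to 50 °C
Reagents that add atoms: none
Why: Mitsunobu reaction, in which PPh3/DIAD turn the equatorial C6–OH into the oxyphosphonium ion of 15 and palmitate displaces it in an SN2 process with inversion (6R to 6S, axial ester trans to O1), while E2 loss is held back because an equatorial leaving group has no antiperiplanar hydrogen, and the quaternary C7a cannot change.

Compound list
1 | 2,2-dimethylpent-4-enal | C=CCC(C)(C)C=O | starting material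
2 | 3,3-dimethylhex-5-en-1-yne | C=CCC(C)(C)C#C | intermediate
3 | 3-(2,2-dimethylbut-3-yn-1-yl)-1,2,4-trioxolane (secondary ozonide of 2, racemic) | C#CC(C)(C)CC1OCOO1 | intermediate
4 | 3,3-dimethylpent-4-ynal | C#CC(C)(C)CC=O | intermediate
5 | tributyl(2-methylallyl)stannane | C=C(C)C[Sn](CCCC)(CCCC)CCCC | starting material
6 | tributyl{[(4S)-2,6,6-trimethyloct-1-en-7-yn-4-yl]oxy}stannane | C=C(C)C[C@H](O[Sn](CCCC)(CCCC)CCCC)CC(C)(C)C#C | intermediate
7 | (S)-2,6,6-trimethyloct-1-en-7-yn-4-ol | C=C(C)C[C@H](O)CC(C)(C)C#C | intermediate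
8 | (S)-tert-butyldimethyl[(2,6,6-trimethyloct-1-en-7-yn-4-yl)oxy]silane | C=C(C)C[C@H](O[Si](C)(C)C(C)(C)C)CC(C)(C)C#C | intermediate
9 | 3-[(2R)-2-(tert-butyldimethylsilyloxy)-4,4-dimethylhex-5-yn-1-yl]-3-methyl-1,2,4-trioxolane (secondary ozonide of 8, mixture at the ring carbon) | CC1(C[C@H](O[Si](C)(C)C(C)(C)C)CC(C)(C)C#C)OCOO1 | intermediate
10 | (R)-4-(tert-butyldimethylsilyloxy)-6,6-dimethyloct-7-yn-2-one | CC(=O)C[C@H](O[Si](C)(C)C(C)(C)C)CC(C)(C)C#C | intermediate
11 | oxamolybdacyclopentene fused to ring A (Mo bonded to C3 and O1; remaining CO and DMF ligands not drawn) | CC(C)(C)[Si](C)(C)O[C@@H]1CC(C)(C)C2=C[Mo]O[C@]2(C)C1 | intermediate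
12 | (6R,7aR)-6-(tert-butyldimethylsilyloxy)-4,4,7a-trimethyl-5,6,7,7a-tetrahydro-1-benzofuran-2(4H)-one | CC(C)(C)[Si](C)(C)O[C@@H]1CC(C)(C)C2=CC(=O)O[C@]2(C)C1 | intermediate
13 | (6R,7aR)-6-hydroxy-4,4,7a-trimethyl-5,6,7,7a-tetrahydro-1-benzofuran-2(4H)-one (6-epi-loliolide; OH equatorial, cis to O1) | O[C@@H]1CC(C)(C)C2=CC(=O)O[C@]2(C)C1 | intermediate
14 | palmitic acid (hexadecanoic acid) | CCCCCCCCCCCCCCCC(=O)O | starting material
15 | [(6R,7aR)-4,4,7a-trimethyl-2-oxo-2,4,5,6,7,7a-hexahydro-1-benzofuran-6-yl]oxytriphenylphosphonium palmitate | CCCCCCCCCCCCCCCC(=O)[O-].c1ccccc1[P+](c1ccccc1)(c1ccccc1)O[C@@H]1CC(C)(C)C2=CC(=O)O[C@]2(C)C1 | intermediate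
16 | (-)-3-O-palmitoylloliolide, (6S,7aR)-4,4,7a-trimethyl-2-oxo-2,4,5,6,7,7a-hexahydro-1-benzofuran-6-yl hexadecanoate | CCCCCCCCCCCCCCCC(=O)O[C@H]1CC(C)(C)C2=CC(=O)O[C@]2(C)C1 | target

Total step count: 8. Longest linear sequence: 8 steps (1 to 16).

Steps most likely to fail

1. Step 6 (hetero-Pauson–Khand reaction).
- **Risk:** The methyl ketone may bind too weakly to zerovalent molybdenum for oxidative cyclisation. Alkyne oligomerisation or slow decay of the reagent would then take over.
- **Fallback:** It uses known chemistry, forms the same C3a–C7a bond, sets out from 8 and comes back at 12. The alkyne of 8 is lithiated (n-BuLi, THF, −78 °C) and acylated with methyl chloroformate to give methyl (S)-6-(tert-butyldimethylsilyloxy)-4,4,8-trimethylnon-8-en-2-ynoate F1. Anti-hydroiodination of the ynoate (NaI, AcOH, heat) gives methyl (2Z,6S)-6-(tert-butyldimethylsilyloxy)-3-iodo-4,4,8-trimethylnona-2,8-dienoate F2. Selective ozonolysis of its electron-rich 1,1-disubstituted alkene (O3, then Me2S) gives methyl (2Z,6R)-6-(tert-butyldimethylsilyloxy)-3-iodo-4,4-dimethyl-8-oxonon-2-enoate F3. An intramolecular Nozaki–Hiyama–Kishi reaction (CrCl2, catalytic NiCl2, DMF) adds the alkenyl chromium centre at C3a to the ketone C7a. The resulting alkoxide then lactonises onto the cis ester to give 12.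

2. Step 8 (Mitsunobu inversion).
- **Risk:** The carboxylate has to approach C6 past the two syn-axial methyl groups on C4 and C7a, and palmitic acid is only weakly acidic. Displacement may therefore be too slow, with unreacted alcohol, elimination or acyl transfer with retention as the outcome.
- **Fallback:** It sets out from 13 and comes back at 16. Oxidation with Dess–Martin periodinane gives (7aR)-4,4,7a-trimethyl-4,5,7,7a-tetrahydro-1-benzofuran-2,6-dione F4. Reduction with LiBH(s-Bu)3 (THF, −78 °C) delivers hydride from the open equatorial side, because the same two axial methyl groups block the axial side, and gives the axial alcohol (-)-loliolide F5. Steglich esterification of F5 with 14 (EDC·HCl, DMAP, CH2Cl2) gives 16.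

3. Step 3 (asymmetric methallylation).
- **Risk:** Facial selectivity on the neopentyl-type aldehyde may be insufficient, and this would erode the enantiopurity of every later compound.
- **Fallback:** It sets out from 2 and comes back at 7, bypassing 4. Epoxidation of the alkene with mCPBA gives racemic 2-(2,2-dimethylbut-3-yn-1-yl)oxirane F6. Hydrolytic kinetic resolution follows, using (R,R)-N,N'-bis(3,5-di-tert-butylsalicylidene)-1,2-cyclohexanediaminocobalt acetate, (salen)Co(OAc), and 0.55 equiv of water. This leaves (R)-2-(2,2-dimethylbut-3-yn-1-yl)oxirane F7. The other enantiomer is hydrolysed to (S)-4,4-dimethylhex-5-yne-1,2-diol F8 and removed. CuI-catalysed opening of F7 at its terminal carbon with an excess of isopropenylmagnesium bromide, CH2=C(CH3)MgBr, gives 7 with C6 retained.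

Further compounds
F1 | step 6 | methyl (S)-6-(tert-butyldimethylsilyloxy)-4,4,8-trimethylnon-8-en-2-ynoate | C=C(C)C[C@H](O[Si](C)(C)C(C)(C)C)CC(C)(C)C#CC(=O)OC
F2 | step 6 | methyl (2Z,6S)-6-(tert-butyldimethylsilyloxy)-3-iodo-4,4,8-trimethylnona-2,8-dienoate | C=C(C)C[C@H](O[Si](C)(C)C(C)(C)C)CC(C)(C)/C(I)=C/C(=O)OC
F3 | step 6 | methyl (2Z,6R)-6-(tert-butyldimethylsilyloxy)-3-iodo-4,4-dimethyl-8-oxonon-2-enoate | CC(=O)C[C@H](O[Si](C)(C)C(C)(C)C)CC(C)(C)/C(I)=C/C(=O)OC
F4 | step 8 | (7aR)-4,4,7a-trimethyl-4,5,7,7a-tetrahydro-1-benzofuran-2,6-dione | O=C1CC(C)(C)C2=CC(=O)O[C@]2(C)C1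
F5 | step 8 | (-)-loliolide, (6S,7aR)-6-hydroxy-4,4,7a-trimethyl-5,6,7,7a-tetrahydro-1-benzofuran-2(4H)-one | O[C@H]1CC(C)(C)C2=CC(=O)O[C@]2(C)C1
F6 | step 3 | racemic 2-(2,2-dimethylbut-3-yn-1-yl)oxirane | C#CC(C)(C)CC1CO1
F7 | step 3 | (R)-2-(2,2-dimethylbut-3-yn-1-yl)oxirane | C#CC(C)(C)C[C@@H]1CO1
F8 | step 3 | (S)-4,4-dimethylhex-5-yne-1,2-diol | C#CC(C)(C)C[C@H](O)CO
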